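The 22-membered ring is opened at C15', the chain methylene lying between C16', the benzylic carbon on ring B, and C14' of the unfunctionalised chain. Since both neighbours can be made electrophilic, C15' is brought in as the acyl-dianion equivalent TosMIC: in one operation it forms the C15'–C16' and C14'–C15' bonds, closes the 22-membered ring and, after acid hydrolysis, leaves a C15' ketone that is later reduced to CH2. The precursor is an acyclic diaryl ether with a bromomethyl group on ring B, a 14-bromotetradecyl chain on ring A and all three phenols as methyl ethers; it is assembled by a B-alkyl Suzuki coupling and an Ullmann etherification.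

Key step: step 5

Remark: the chain is numbered C1' (on ring A) to C16' (benzylic, on ring B); ring A is the 1,3,5-trisubstituted ring and ring B the ring that carries the bridging oxygen between a methoxy group and C16'; compounds 1, 2, 5 and 10 are taken as purchasable.

Step 1
Reactants: 1 3-bromo-5-methoxyphenol; 2 tetradeca-1,13-diene
Product: 4 3-methoxy-5-(tetradec-13-en-1-yl)phenol, via alkylborane 3 (not isolated)
Conditions: 9-BBN (1.0 equiv), 2 (4 equiv), THF, 0 °C to rt; then 1 (0.8 equiv), Pd(dppf)Cl2 (5 mol%), K3PO4 (aq, 3.5 equiv), THF/DMF, 60 °C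
Reagents that add atoms: none
Why: B-alkyl Suzuki–Miyaura coupling, in which 9-BBN should add anti-Markovnikov to one terminus of the diene (the excess of diene favours mono-hydroboration) and the primary alkylborane should then transmetalate as its borate to the arylpalladium bromide formed from 1, the phenoxide being tolerated because extra base is supplied.

Step 2
Reactants: 4 3-methoxy-5-(tetradec-13-en-1-yl)phenol; 5 2-bromo-3,5-dimethoxybenzaldehyde
Product: 6 3,5-dimethoxy-2-[3-methoxy-5-(tetradec-13-en-1-yl)phenoxy]benzaldehyde
Conditions: 5 (1.2 equiv), CuI (10 mol%), picolinic acid (20 mol%), K3PO4 (2 equiv), DMSO, 90 °C, Ar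
Reagents that add atoms: none
Why: Ullmann-type copper-catalysed diaryl ether synthesis, in which the unhindered phenoxide of 4 should replace the bromide of 5, whose ortho-formyl group activates the C–Br bond toward monovalent copper, while the picolinate ligand is suited to ortho-substituted partners and the terminal alkene is inert.

Step 3
Reactants: 6 3,5-dimethoxy-2-[3-methoxy-5-(tetradec-13-en-1-yl)phenoxy]benzaldehyde
Product: 8 14-{3-[2-(hydroxymethyl)-4,6-dimethoxyphenoxy]-5-methoxyphenyl}tetradecan-1-ol, via bis-boron adduct 7 (not isolated)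
Conditions: 9-BBN (3 equiv), THF, 0 °C to rt; then NaOH (aq), H2O2, 0 °C to rt
Reagents that add atoms: hydrogen peroxide, OO
Why: Hydroboration–oxidation, in which excess 9-BBN should both reduce the aryl aldehyde to its B-benzyloxy borinate and add anti-Markovnikov to the terminal alkene, so that alkaline peroxide, which meets no aldehyde any more, oxidises the primary C–B bond and releases both primary alcohols in one operation.

Step 4
Reactants: 8 14-{3-[2-(hydroxymethyl)-4,6-dimethoxyphenoxy]-5-methoxyphenyl}tetradecan-1-ol
Product: 9 1-(14-bromotetradecyl)-3-[2-(bromomethyl)-4,6-dimethoxyphenoxy]-5-methoxybenzene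
Conditions: CBr4 (2.6 equiv), PPh3 (2.6 equiv), CH2Cl2, 0 °C to rt
Reagents that add atoms: carbon tetrabromide, BrC(Br)(Br)Br
Why: Appel reaction, in which both primary alcohols (benzylic and aliphatic) should be converted through their alkoxyphosphonium salts into bromides by SN2 under neutral conditions that leave the aryl ethers untouched.

Step 5
Reactants: 9 1-(14-bromotetradecyl)-3-[2-(bromomethyl)-4,6-dimethoxyphenoxy]-5-methoxybenzene; 10 tosylmethyl isocyanide (TosMIC)
Product: 13 15'-oxogrevirobstol B tri-O-methyl ether, via open-chain monoalkylated tosyl isocyanide 11 (not isolated), via macrocyclic tosyl isocyanide 12 (not isolated)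
Conditions: 9 + 10 (1.1 equiv) in DMF added by syringe pump (12 h) to NaH (5 equiv), n-Bu4NI (0.1 equiv), DMF, rt, final ca. 2 mM; then conc. HCl, CH2Cl2, rt
Reagents that add atoms: tosylmethyl isocyanide 10, [C-]#[N+]CS(=O)(=O)c1ccc(C)cc1 (supplies C15'); water, O (supplies the carbonyl oxygen)
Why: NaH deprotonates TosMIC and the sulfonyl- and isocyanide-stabilised carbanion should displace the benzylic bromide at C16' of ring B by SN2; a second deprotonation of 11 gives a carbanion that displaces the primary bromide at C14' within the same molecule, and aqueous HCl then hydrates the isocyanide and expels sulfinate to unmask the C15' ketone. The closest known reaction type is the van Leusen dialkylation of TosMIC with dihalides, which is established for cyclophanones and large-ring ketones. The 22-membered ring is closed by an exo-tet SN2 displacement (22-exo-tet) at C14'. No stereocentre remains, since the quaternary C15' of 12 is formed racemic and becomes trigonal on hydrolysis. The step needs benzylic-before-primary alkylation and ring closure ahead of oligomerisation; the first is secured by the higher SN2 reactivity of the benzylic bromide, the second by slow co-addition at high dilution and by iodide catalysis of the ring-closing displacement.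

Step 6
Reactants: 13 15'-oxogrevirobstol B tri-O-methyl ether
Product: 15 grevirobstol B tri-O-methyl ether, via macrocyclic hydrazone 14 (not isolated)
Conditions: N2H4·H2O, KOH, diethylene glycol, 130 °C, then 200 °C with removal of water
Reagents that add atoms: none
Why: Wolff–Kishner reduction (Huang-Minlon procedure), in which the unhindered ketone should form its hydrazone and lose dinitrogen under base to give the C15' methylene, the aryl methyl ethers and the diaryl ether being stable to hydroxide and no stereocentre being at stake.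

Step 7
Reactants: 15 grevirobstol B tri-O-methyl ether
Product: 16 grevirobstol B
Conditions: BBr3 (6 equiv), CH2Cl2, −78 °C to rt; then MeOH/H2O, work-up under Ar
Reagents that add atoms: none
Why: Lewis-acid ether cleavage with BBr3, in which bromide attacks the methyl carbon of each boron-complexed aryl methyl ether by SN2, whereas the diaryl ether offers no sp3 carbon for attack and should survive.

Compound list
1 | 3-bromo-5-methoxyphenol | COc1cc(O)cc(Br)c1 | starting material
2 | tetradeca-1,13-diene | C=CCCCCCCCCCCCC=C | starting material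
3 | 9-(tetradec-13-en-1-yl)-9-borabicyclo[3.3.1]nonane (formed in the flask, not isolated) | C=CCCCCCCCCCCCCB1C2CCCC1CCC2 | intermediate
4 | 3-methoxy-5-(tetradec-13-en-1-yl)phenol | COc1cc(O)cc(CCCCCCCCCCCCC=C)c1 | intermediate
5 | 2-bromo-3,5-dimethoxybenzaldehyde | COc1cc(OC)c(Br)c(C=O)c1 | starting material
6 | 3,5-dimethoxy-2-[3-methoxy-5-(tetradec-13-en-1-yl)phenoxy]benzaldehyde | COc1cc(OC)c(Oc2cc(OC)cc(CCCCCCCCCCCCC=C)c2)c(C=O)c1 | intermediate
7 | bis-boron adduct of 6: B-benzyloxy-9-BBN at the ring B CH2O group and B-alkyl-9-BBN at C14' (formed in the flask, not isolated) | COc1cc(CCCCCCCCCCCCCCB2C3CCCC2CCC3)cc(Oc2c(OC)cc(OC)cc2COB2C3CCCC2CCC3)c1 | intermediate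
8 | 14-{3-[2-(hydroxymethyl)-4,6-dimethoxyphenoxy]-5-methoxyphenyl}tetradecan-1-ol | COc1cc(CCCCCCCCCCCCCCO)cc(Oc2c(OC)cc(OC)cc2CO)c1 | intermediate
9 | 1-(14-bromotetradecyl)-3-[2-(bromomethyl)-4,6-dimethoxyphenoxy]-5-methoxybenzene (cyclisation precursor) | COc1cc(CCCCCCCCCCCCCCBr)cc(Oc2c(OC)cc(OC)cc2CBr)c1 | intermediate
10 | tosylmethyl isocyanide (TosMIC) | [C-]#[N+]CS(=O)(=O)c1ccc(C)cc1 | starting material
11 | 1-(14-bromotetradecyl)-3-{2-[2-isocyano-2-(4-methylbenzenesulfonyl)ethyl]-4,6-dimethoxyphenoxy}-5-methoxybenzene (racemic, formed in the flask, not isolated) | COc1cc(CCCCCCCCCCCCCCBr)cc(Oc2c(OC)cc(OC)cc2CC([N+]#[C-])S(=O)(=O)c2ccc(C)cc2)c1 | intermediate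
12 | 15'-isocyano-15'-(4-methylbenzenesulfonyl)grevirobstol B tri-O-methyl ether (racemic 22-membered macrocycle, not isolated) | COc1cc2cc(c1)Oc1c(OC)cc(OC)cc1CC([N+]#[C-])(S(=O)(=O)c1ccc(C)cc1)CCCCCCCCCCCCCC2 | intermediate
13 | 15'-oxogrevirobstol B tri-O-methyl ether (22-membered ketone) | COc1cc2cc(c1)Oc1c(OC)cc(OC)cc1CC(=O)CCCCCCCCCCCCCC2 | intermediate
14 | hydrazone of 13 at C15' (formed in the flask, not isolated) | COc1cc2cc(c1)Oc1c(OC)cc(OC)cc1CC(=NN)CCCCCCCCCCCCCC2 | intermediate
15 | grevirobstol B tri-O-methyl ether | COc1cc2cc(c1)Oc1c(OC)cc(OC)cc1CCCCCCCCCCCCCCCC2 | intermediate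
16 | grevirobstol B | Oc1cc2cc(c1)Oc1c(O)cc(O)cc1CCCCCCCCCCCCCCCC2 | target

Total step count: 7. Longest linear sequence: 7 steps (1 or 2 to 16); 5 and 10 enter as purchased partners.

Steps most likely to fail

Step 5. Intermolecular alkylation may outrun ring closure, giving dimers and oligomers, or the second alkylation at the primary bromide may stall. The fallback replaces the double alkylation by ring-closing metathesis; it sets out from 6 and comes back at 15, so that steps 5 and 6 are bypassed. NaBH4 (MeOH, 0 °C) should reduce 6 to {3,5-dimethoxy-2-[3-methoxy-5-(tetradec-13-en-1-yl)phenoxy]phenyl}methanol F1, and CBr4/PPh3 should give 1-(bromomethyl)-3,5-dimethoxy-2-[3-methoxy-5-(tetradec-13-en-1-yl)phenoxy]benzene F2. Allylmagnesium bromide (THF, 0 °C) should displace the benzylic bromide to give 1-(but-3-en-1-yl)-3,5-dimethoxy-2-[3-methoxy-5-(tetradec-13-en-1-yl)phenoxy]benzene F3. Ring-closing metathesis with second-generation Grubbs catalyst (CH2Cl2, 40 °C, high dilution) should close the same 22-membered ring as 13',14'-didehydrogrevirobstol B tri-O-methyl ether F4, expected as an E/Z mixture, and hydrogenation (H2, Pd/C, EtOAc) should give 15.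

Step 2. Insertion of copper into the doubly ortho-substituted, electron-rich C–Br bond of 5 may be slow, so that hydrodebromination or degradation of the aldehyde competes with etherification. The fallback inverts the roles of the rings, ring B serving as the phenol and ring A as the halide; it sets out from 2 and comes back at 6. Alkylborane 3, made from 2 as in step 1, should couple with 1-bromo-3-iodo-5-methoxybenzene at the C–I bond only (Pd(dppf)Cl2, K3PO4, THF/DMF, rt), since zerovalent palladium inserts into C–I much faster than into C–Br, to give 1-bromo-3-methoxy-5-(tetradec-13-en-1-yl)benzene F5. Magnesium-mediated ortho-formylation of 2,4-dimethoxyphenol (MgCl2, Et3N, paraformaldehyde, MeCN, reflux) should give 2-hydroxy-3,5-dimethoxybenzaldehyde F6. Copper-catalysed coupling of F6 with the unhindered bromide F5 (CuI, picolinic acid, K3PO4, DMSO, 100 °C) should then give 6.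

Step 1. The two alkene termini of 2 may be differentiated poorly, so that double hydroboration and then double arylation erode the yield. The fallback uses a chain whose ends already differ; it sets out from 1 and comes back at 8. Copper-catalysed coupling of 11-bromoundecan-1-ol with excess allylmagnesium bromide (Li2CuCl4 cat., THF, 0 °C) should give tetradec-13-en-1-ol F7. 9-BBN (2.2 equiv) should convert it into 9-{14-[(9-borabicyclo[3.3.1]nonan-9-yl)oxy]tetradecyl}-9-borabicyclo[3.3.1]nonane F8, which is not isolated and should couple with 1 under the conditions of step 1 to give 14-(3-hydroxy-5-methoxyphenyl)tetradecan-1-ol F9. The conditions of step 2, which arylate a phenol in preference to an aliphatic alcohol, should join F9 and 5 to 2-[3-(14-hydroxytetradecyl)-5-methoxyphenoxy]-3,5-dimethoxybenzaldehyde F10, and NaBH4 (MeOH, 0 °C) should reduce it to 8.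

Further compounds
F1 | step 5 | {3,5-dimethoxy-2-[3-methoxy-5-(tetradec-13-en-1-yl)phenoxy]phenyl}methanol | COc1cc(OC)c(Oc2cc(OC)cc(CCCCCCCCCCCCC=C)c2)c(CO)c1
F2 | step 5 | 1-(bromomethyl)-3,5-dimethoxy-2-[3-methoxy-5-(tetradec-13-en-1-yl)phenoxy]benzene | COc1cc(OC)c(Oc2cc(OC)cc(CCCCCCCCCCCCC=C)c2)c(CBr)c1
F3 | step 5 | 1-(but-3-en-1-yl)-3,5-dimethoxy-2-[3-methoxy-5-(tetradec-13-en-1-yl)phenoxy]benzene | COc1cc(OC)c(Oc2cc(OC)cc(CCCCCCCCCCCCC=C)c2)c(CCC=C)c1
F4 | step 5 | 13',14'-didehydrogrevirobstol B tri-O-methyl ether (E/Z mixture, geometry not specified) | COc1cc2cc(c1)Oc1c(OC)cc(OC)cc1CCC=CCCCCCCCCCCCC2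
F5 | step 2 | 1-bromo-3-methoxy-5-(tetradec-13-en-1-yl)benzene | COc1cc(Br)cc(CCCCCCCCCCCCC=C)c1
F6 | step 2 | 2-hydroxy-3,5-dimethoxybenzaldehyde | COc1cc(OC)c(O)c(C=O)c1
F7 | step 1 | tetradec-13-en-1-ol | C=CCCCCCCCCCCCCO
F8 | step 1 | 9-{14-[(9-borabicyclo[3.3.1]nonan-9-yl)oxy]tetradecyl}-9-borabicyclo[3.3.1]nonane | O(B1C2CCCC1CCC2)CCCCCCCCCCCCCCB1C2CCCC1CCC2
F9 | step 1 | 14-(3-hydroxy-5-methoxyphenyl)tetradecan-1-ol | COc1cc(O)cc(CCCCCCCCCCCCCCO)c1
F10 | step 1 | 2-[3-(14-hydroxytetradecyl)-5-methoxyphenoxy]-3,5-dimethoxybenzaldehyde | COc1cc(OC)c(Oc2cc(OC)cc(CCCCCCCCCCCCCCO)c2)c(C=O)c1
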